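**Retrosynthetic overview** (target locants C1–C8a; side chain C1'–C7')
1. Pyran ring, formed last: O2–C3 bond by 6-endo oxa-Michael addition of the C1 alkoxide to a 3-alkynylcyclohexenone; C3–C1' bond by Sonogashira coupling with an E-vinyl iodide.
2. Ring B, formed first: C4a=C5 by intramolecular aldol condensation of a methyl ketone onto an ynone whose carbonyl comes from a Weinreb amide.
3. Key disconnection C6–C7: a metalated enol ether (acetyl anion equivalent) adds to an unprotected α-hydroxy methyl ketone under Cram-chelate control and sets C7.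
4. C8 and C8a: Evans syn-aldol of a 3-silyloxypropanoyl oxazolidinone with methacrolein, then ozonolysis to the methyl ketone.
5. Side chain: L-isoleucine supplies C4' and C5'; chelation-controlled MeMgBr addition to an E-stannyl enone sets C3'.

Assumption: 3-[(tert-butyldimethylsilyl)oxy]propanoic acid (1) is bought as a catalogue compound.

**Route**

Step 1
Reactants: 1 3-[(tert-butyldimethylsilyl)oxy]propanoic acid; 2 (4S)-4-benzyl-1,3-oxazolidin-2-one
Product: 4 (4S)-4-benzyl-3-{3-[(tert-butyldimethylsilyl)oxy]propanoyl}-1,3-oxazolidin-2-one, via mixed pivalic anhydride 3 (not isolated)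
Conditions: PivCl, Et3N, THF, −20 °C; then LiCl, 2, −20 °C to rt
Reagents that add atoms: none
Why: N-acylation of the oxazolidinone through a mixed anhydride (auxiliary loading) is a routine acyl transfer that leaves the silyl ether intact and creates no stereocentre.

Step 2
Reactants: 4 (4S)-4-benzyl-3-{3-[(tert-butyldimethylsilyl)oxy]propanoyl}-1,3-oxazolidin-2-one; 5 2-methylprop-2-enal
Product: 7 (4S)-4-benzyl-3-[(2S,3S)-2-{[(tert-butyldimethylsilyl)oxy]methyl}-3-hydroxy-4-methylpent-4-enoyl]-1,3-oxazolidin-2-one, via Z-boron enolate 6 (not isolated)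
Conditions: Bu2BOTf, iPr2NEt, CH2Cl2, −78 to 0 °C; then 5, −78 to 0 °C; pH 7 buffer, MeOH, H2O2
Reagents that add atoms: none
Why: Evans syn-aldol reaction, in which the Z-boron enolate reacts through a Zimmerman–Traxler chair with one face shielded by the (S)-benzyl group, setting the 2S,3S pair that becomes C8a and C8 of the target.

Step 3
Reactants: 7 (4S)-4-benzyl-3-[(2S,3S)-2-{[(tert-butyldimethylsilyl)oxy]methyl}-3-hydroxy-4-methylpent-4-enoyl]-1,3-oxazolidin-2-one
Product: 8 (2S,3S)-2-{[(tert-butyldimethylsilyl)oxy]methyl}-3-hydroxy-N-methoxy-N,4-dimethylpent-4-enamide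
Conditions: MeNH(OMe)·HCl, AlMe3, CH2Cl2, −20 to 0 °C
Reagents that add atoms: N,O-dimethylhydroxylamine hydrochloride, CNOC.Cl
Why: Aluminium amide transamidation of the β-hydroxy imide (Weinreb amide formation) releases the auxiliary without touching either stereocentre.

Step 4
Reactants: 8 (2S,3S)-2-{[(tert-butyldimethylsilyl)oxy]methyl}-3-hydroxy-N-methoxy-N,4-dimethylpent-4-enamide
Product: 10 (2S,3S)-2-{[(tert-butyldimethylsilyl)oxy]methyl}-3-hydroxy-N-methoxy-N-methyl-4-oxopentanamide, via ozonide 9 (not isolated)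
Conditions: O3, CH2Cl2, −78 °C; then PPh3, −78 °C to rt
Reagents that add atoms: ozone, [O-][O+]=O
Why: Ozonolysis with reductive work-up cleaves the only alkene to the methyl ketone and involves no stereocentre; the α-hydroxy ketone is used at once.

Step 5
Reactants: 10 (2S,3S)-2-{[(tert-butyldimethylsilyl)oxy]methyl}-3-hydroxy-N-methoxy-N-methyl-4-oxopentanamide; 11 ethoxyethene
Product: 14 (2S,3S,4R)-2-{[(tert-butyldimethylsilyl)oxy]methyl}-5-ethoxy-3,4-dihydroxy-N-methoxy-N,4-dimethylhex-5-enamide, via 1-ethoxyvinyllithium 12 (not isolated), via (1-ethoxyvinyl)magnesium bromide 13 (not isolated)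
Conditions: 11, tBuLi, THF, −78 to 0 °C; MgBr2·OEt2, −78 °C; then 10, −78 °C; aq NH4Cl
Reagents that add atoms: none
Why: Addition of an acyl anion equivalent (metalated enol ether) to the ketone joins two carbonyl-level carbons (C6–C7); the magnesium alkoxide of the free α-hydroxyl forms a five-membered Cram chelate and the nucleophile enters from the side of the α-hydrogen, giving the 4R carbinol (C7 of the target), while the Weinreb amide does not react at −78 °C.

Step 6
Reactants: 14 (2S,3S,4R)-2-{[(tert-butyldimethylsilyl)oxy]methyl}-5-ethoxy-3,4-dihydroxy-N-methoxy-N,4-dimethylhex-5-enamide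
Product: 15 (2S,3S,4R)-2-{[(tert-butyldimethylsilyl)oxy]methyl}-5-ethoxy-N-methoxy-N,4-dimethyl-3,4-bis[(triethylsilyl)oxy]hex-5-enamide
Conditions: Et3SiOTf, 2,6-lutidine, CH2Cl2, −78 to −20 °C
Reagents that add atoms: triethylsilyl trifluoromethanesulfonate, CC[Si](CC)(CC)OS(=O)(=O)C(F)(F)F
Why: Silyl triflate silylation of both hydroxyls under buffered basic conditions stops the C8 oxygen from adding to the ynone made next and changes no stereocentre.

Step 7
Reactants: 15 (2S,3S,4R)-2-{[(tert-butyldimethylsilyl)oxy]methyl}-5-ethoxy-N-methoxy-N,4-dimethyl-3,4-bis[(triethylsilyl)oxy]hex-5-enamide; 16 ethynyltrimethylsilane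
Product: 19 (4S,5S,6R)-4-{[(tert-butyldimethylsilyl)oxy]methyl}-6-methyl-5,6-bis[(triethylsilyl)oxy]-1-(trimethylsilyl)oct-1-yne-3,7-dione, via lithium (trimethylsilyl)acetylide 17 (not isolated), via enol ether ynone 18 (not isolated)
Conditions: 16, nBuLi, THF, −78 °C; then 15, −78 to −20 °C; 0.1 M HCl, THF, 0 °C
Reagents that add atoms: water, O
Why: Weinreb ketone synthesis, in which the chelated tetrahedral adduct prevents over-addition and the dilute acid quench releases the ynone and hydrolyses the enol ether to the methyl ketone.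

Step 8
Reactants: 19 (4S,5S,6R)-4-{[(tert-butyldimethylsilyl)oxy]methyl}-6-methyl-5,6-bis[(triethylsilyl)oxy]-1-(trimethylsilyl)oct-1-yne-3,7-dione
Product: 22 (4S,5S,6R)-4-{[(tert-butyldimethylsilyl)oxy]methyl}-6-methyl-5,6-bis[(triethylsilyl)oxy]-3-[(trimethylsilyl)ethynyl]cyclohex-2-en-1-one, via aldol adduct 20 (not isolated), via tertiary mesylate 21 (not isolated)
Conditions: LiN(SiMe3)2, THF, −78 °C; then MsCl, Et3N, −78 to 0 °C
Reagents that add atoms: none
Why: Intramolecular aldol condensation, in which the kinetic enolate of the unhindered methyl ketone closes a six-membered ring on the electrophilic ynone carbonyl and the tertiary alkoxide leaves as its mesylate (E1cB), forming ring B without touching the stereocentres.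

Step 9
Reactants: 23 L-isoleucine
Product: 24 (2S,3S)-2-hydroxy-3-methylpentanoic acid
Conditions: NaNO2, 1 M H2SO4, 0 °C to rt
Reagents that add atoms: water, O
Why: Diazotisation and hydrolysis of the α-amino acid proceed with net retention (double inversion through the α-lactone), so both stereocentres of isoleucine are kept.

Step 10
Reactants: 24 (2S,3S)-2-hydroxy-3-methylpentanoic acid
Product: 25 (2S,3S)-2-hydroxy-N-methoxy-N,3-dimethylpentanamide
Conditions: MeNH(OMe)·HCl, EDC·HCl, HOBt, N-methylmorpholine, CH2Cl2, 0 °C to rt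
Reagents that add atoms: N,O-dimethylhydroxylamine hydrochloride, CNOC.Cl
Why: Carbodiimide amide coupling to the Weinreb amide, with the amine outcompeting the secondary hydroxyl and no epimerisation of the α-centre.

Step 11
Reactants: 25 (2S,3S)-2-hydroxy-N-methoxy-N,3-dimethylpentanamide; 26 (E)-1,2-bis(tributylstannyl)ethene
Product: 28 (1E,4S,5S)-4-hydroxy-5-methyl-1-(tributylstannyl)hept-1-en-3-one, via (E)-2-(tributylstannyl)vinyllithium 27 (not isolated)
Conditions: 26, nBuLi, THF, −78 °C; then 25, −78 to −40 °C; cold aq NH4Cl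
Reagents that add atoms: none
Why: Tin–lithium exchange gives the E-vinyllithium with retention, and Weinreb ketone synthesis (one equivalent consumed by the hydroxyl) gives the enone without over-addition.

Step 12
Reactants: 28 (1E,4S,5S)-4-hydroxy-5-methyl-1-(tributylstannyl)hept-1-en-3-one
Product: 29 (1E,3R,4S,5S)-3,5-dimethyl-1-(tributylstannyl)hept-1-ene-3,4-diol
Conditions: MeMgBr, THF, −78 °C; aq NH4Cl
Reagents that add atoms: methylmagnesium bromide, C[Mg]Br
Why: Cram-chelate-controlled Grignard 1,2-addition, in which the magnesium alkoxide locks the ketone and methyl adds from the side of the α-hydrogen, setting the 3R tertiary carbinol (C3' of the target).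

Step 13
Reactants: 29 (1E,3R,4S,5S)-3,5-dimethyl-1-(tributylstannyl)hept-1-ene-3,4-diol
Product: 30 (1E,3R,4S,5S)-1-iodo-3,5-dimethylhept-1-ene-3,4-diol
Conditions: I2, CH2Cl2, 0 °C
Reagents that add atoms: iodine, I-I
Why: Iododestannylation is an ipso electrophilic substitution that retains the E geometry and leaves the diol untouched.

Step 14
Reactants: 22 (4S,5S,6R)-4-{[(tert-butyldimethylsilyl)oxy]methyl}-6-methyl-5,6-bis[(triethylsilyl)oxy]-3-[(trimethylsilyl)ethynyl]cyclohex-2-en-1-one; 30 (1E,3R,4S,5S)-1-iodo-3,5-dimethylhept-1-ene-3,4-diol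
Product: 32 (4S,5S,6R)-4-{[(tert-butyldimethylsilyl)oxy]methyl}-3-[(3E,5R,6S,7S)-5,6-dihydroxy-5,7-dimethylnon-3-en-1-yn-1-yl]-6-methyl-5,6-bis[(triethylsilyl)oxy]cyclohex-2-en-1-one, via terminal alkyne 31 (not isolated)
Conditions: Pd(PPh3)4 (5 mol %), CuI (10 mol %), K2CO3, MeOH/THF, degassed, rt
Reagents that add atoms: none
Why: Sonogashira coupling after in situ methanolysis of the alkynylsilane keeps the free alkyne concentration low and joins the sp and sp2 carbons with retention of the E geometry.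

Step 15
Reactants: 32 (4S,5S,6R)-4-{[(tert-butyldimethylsilyl)oxy]methyl}-3-[(3E,5R,6S,7S)-5,6-dihydroxy-5,7-dimethylnon-3-en-1-yn-1-yl]-6-methyl-5,6-bis[(triethylsilyl)oxy]cyclohex-2-en-1-one
Product: 34 (7R,8S,8aS)-3-[(1E,3R,4S,5S)-3,4-dihydroxy-3,5-dimethylhept-1-en-1-yl]-7,8-dihydroxy-7-methyl-8,8a-dihydro-1H-isochromen-6(7H)-one, via pentaol enynone 33 (not isolated)
Conditions: Bu4NF, THF, 0 °C to rt; aq NH4Cl
Reagents that add atoms: none
Why: Fluoride desilylation followed by intramolecular 6-endo-dig oxa-Michael (1,6-) addition of the primary alkoxide to the alkyne terminus of the enynone, the only position that gives a stabilised allenyl enolate, closes the pyran ring and creates no stereocentre.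

**Compound list**
1 | 3-[(tert-butyldimethylsilyl)oxy]propanoic acid | CC(C)(C)[Si](C)(C)OCCC(=O)O | starting material
2 | (4S)-4-benzyl-1,3-oxazolidin-2-one | O=C1OC[C@H](Cc2ccccc2)N1 | starting material
3 | 3-[(tert-butyldimethylsilyl)oxy]propanoic pivalic anhydride | CC(C)(C)C(=O)OC(=O)CCO[Si](C)(C)C(C)(C)C | intermediate
4 | (4S)-4-benzyl-3-{3-[(tert-butyldimethylsilyl)oxy]propanoyl}-1,3-oxazolidin-2-one | O=C1OC[C@H](Cc2ccccc2)N1C(=O)CCO[Si](C)(C)C(C)(C)C | intermediate
5 | 2-methylprop-2-enal (methacrolein) | CC(=C)C=O | starting material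
6 | dibutylboron Z-enolate of 4 (boron–oxygen cis to the silyloxymethyl group) | CCCCB(CCCC)O/C(=C\CO[Si](C)(C)C(C)(C)C)N1[C@@H](Cc2ccccc2)COC1=O | intermediate
7 | (4S)-4-benzyl-3-[(2S,3S)-2-{[(tert-butyldimethylsilyl)oxy]methyl}-3-hydroxy-4-methylpent-4-enoyl]-1,3-oxazolidin-2-one | C=C(C)[C@@H](O)[C@@H](C(=O)N1[C@@H](Cc2ccccc2)COC1=O)CO[Si](C)(C)C(C)(C)C | intermediate
8 | (2S,3S)-2-{[(tert-butyldimethylsilyl)oxy]methyl}-3-hydroxy-N-methoxy-N,4-dimethylpent-4-enamide | C=C(C)[C@@H](O)[C@@H](C(=O)N(C)OC)CO[Si](C)(C)C(C)(C)C | intermediate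
9 | ozonide of 8: (2S,3S)-2-{[(tert-butyldimethylsilyl)oxy]methyl}-3-hydroxy-N-methoxy-N-methyl-3-(3-methyl-1,2,4-trioxolan-3-yl)propanamide, both epimers at the trioxolane carbon | CC1(OOCO1)[C@@H](O)[C@@H](C(=O)N(C)OC)CO[Si](C)(C)C(C)(C)C | intermediate
10 | (2S,3S)-2-{[(tert-butyldimethylsilyl)oxy]methyl}-3-hydroxy-N-methoxy-N-methyl-4-oxopentanamide | CC(=O)[C@@H](O)[C@@H](C(=O)N(C)OC)CO[Si](C)(C)C(C)(C)C | intermediate
11 | ethoxyethene (ethyl vinyl ether) | C=COCC | starting material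
12 | 1-ethoxyvinyllithium | [Li]C(=C)OCC | intermediate
13 | (1-ethoxyvinyl)magnesium bromide | Br[Mg]C(=C)OCC | intermediate
14 | (2S,3S,4R)-2-{[(tert-butyldimethylsilyl)oxy]methyl}-5-ethoxy-3,4-dihydroxy-N-methoxy-N,4-dimethylhex-5-enamide | C=C(OCC)[C@](C)(O)[C@@H](O)[C@@H](C(=O)N(C)OC)CO[Si](C)(C)C(C)(C)C | intermediate
15 | (2S,3S,4R)-2-{[(tert-butyldimethylsilyl)oxy]methyl}-5-ethoxy-N-methoxy-N,4-dimethyl-3,4-bis[(triethylsilyl)oxy]hex-5-enamide | C=C(OCC)[C@](C)(O[Si](CC)(CC)CC)[C@@H](O[Si](CC)(CC)CC)[C@@H](C(=O)N(C)OC)CO[Si](C)(C)C(C)(C)C | intermediate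
16 | ethynyltrimethylsilane | C#C[Si](C)(C)C | starting material
17 | lithium (trimethylsilyl)acetylide | [Li]C#C[Si](C)(C)C | intermediate
18 | (4S,5S,6R)-4-{[(tert-butyldimethylsilyl)oxy]methyl}-7-ethoxy-6-methyl-5,6-bis[(triethylsilyl)oxy]-1-(trimethylsilyl)oct-7-en-1-yn-3-one | C=C(OCC)[C@](C)(O[Si](CC)(CC)CC)[C@@H](O[Si](CC)(CC)CC)[C@@H](C(=O)C#C[Si](C)(C)C)CO[Si](C)(C)C(C)(C)C | intermediate
19 | (4S,5S,6R)-4-{[(tert-butyldimethylsilyl)oxy]methyl}-6-methyl-5,6-bis[(triethylsilyl)oxy]-1-(trimethylsilyl)oct-1-yne-3,7-dione | CC(=O)[C@](C)(O[Si](CC)(CC)CC)[C@@H](O[Si](CC)(CC)CC)[C@@H](C(=O)C#C[Si](C)(C)C)CO[Si](C)(C)C(C)(C)C | intermediate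
20 | (2R,3S,4S)-4-{[(tert-butyldimethylsilyl)oxy]methyl}-5-hydroxy-2-methyl-2,3-bis[(triethylsilyl)oxy]-5-[(trimethylsilyl)ethynyl]cyclohexan-1-one, C5 epimers | C[Si](C)(C)C#CC1(O)CC(=O)[C@](C)(O[Si](CC)(CC)CC)[C@@H](O[Si](CC)(CC)CC)[C@@H]1CO[Si](C)(C)C(C)(C)C | intermediate
21 | methanesulfonate of 20 at the tertiary hydroxyl | C[Si](C)(C)C#CC1(OS(C)(=O)=O)CC(=O)[C@](C)(O[Si](CC)(CC)CC)[C@@H](O[Si](CC)(CC)CC)[C@@H]1CO[Si](C)(C)C(C)(C)C | intermediate
22 | (4S,5S,6R)-4-{[(tert-butyldimethylsilyl)oxy]methyl}-6-methyl-5,6-bis[(triethylsilyl)oxy]-3-[(trimethylsilyl)ethynyl]cyclohex-2-en-1-one | C[Si](C)(C)C#CC1=CC(=O)[C@](C)(O[Si](CC)(CC)CC)[C@@H](O[Si](CC)(CC)CC)[C@@H]1CO[Si](C)(C)C(C)(C)C | intermediate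
23 | L-isoleucine | CC[C@H](C)[C@H](N)C(=O)O | starting material
24 | (2S,3S)-2-hydroxy-3-methylpentanoic acid | CC[C@H](C)[C@H](O)C(=O)O | intermediate
25 | (2S,3S)-2-hydroxy-N-methoxy-N,3-dimethylpentanamide | CC[C@H](C)[C@H](O)C(=O)N(C)OC | intermediate
26 | (E)-1,2-bis(tributylstannyl)ethene | CCCC[Sn](CCCC)(CCCC)/C=C/[Sn](CCCC)(CCCC)CCCC | starting material
27 | (E)-2-(tributylstannyl)vinyllithium | [Li]/C=C/[Sn](CCCC)(CCCC)CCCC | intermediate
28 | (1E,4S,5S)-4-hydroxy-5-methyl-1-(tributylstannyl)hept-1-en-3-one | CC[C@H](C)[C@H](O)C(=O)/C=C/[Sn](CCCC)(CCCC)CCCC | intermediate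
29 | (1E,3R,4S,5S)-3,5-dimethyl-1-(tributylstannyl)hept-1-ene-3,4-diol | CC[C@H](C)[C@H](O)[C@](C)(O)/C=C/[Sn](CCCC)(CCCC)CCCC | intermediate
30 | (1E,3R,4S,5S)-1-iodo-3,5-dimethylhept-1-ene-3,4-diol | CC[C@H](C)[C@H](O)[C@](C)(O)/C=C/I | intermediate
31 | (4S,5S,6R)-4-{[(tert-butyldimethylsilyl)oxy]methyl}-3-ethynyl-6-methyl-5,6-bis[(triethylsilyl)oxy]cyclohex-2-en-1-one | C#CC1=CC(=O)[C@](C)(O[Si](CC)(CC)CC)[C@@H](O[Si](CC)(CC)CC)[C@@H]1CO[Si](C)(C)C(C)(C)C | intermediate
32 | (4S,5S,6R)-4-{[(tert-butyldimethylsilyl)oxy]methyl}-3-[(3E,5R,6S,7S)-5,6-dihydroxy-5,7-dimethylnon-3-en-1-yn-1-yl]-6-methyl-5,6-bis[(triethylsilyl)oxy]cyclohex-2-en-1-one | CC[C@H](C)[C@H](O)[C@](C)(O)/C=C/C#CC1=CC(=O)[C@](C)(O[Si](CC)(CC)CC)[C@@H](O[Si](CC)(CC)CC)[C@@H]1CO[Si](C)(C)C(C)(C)C | intermediate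
33 | (4S,5S,6R)-3-[(3E,5R,6S,7S)-5,6-dihydroxy-5,7-dimethylnon-3-en-1-yn-1-yl]-5,6-dihydroxy-4-(hydroxymethyl)-6-methylcyclohex-2-en-1-one | CC[C@H](C)[C@H](O)[C@](C)(O)/C=C/C#CC1=CC(=O)[C@](C)(O)[C@@H](O)[C@@H]1CO | intermediate
34 | (7R,8S,8aS)-3-[(1E,3R,4S,5S)-3,4-dihydroxy-3,5-dimethylhept-1-en-1-yl]-7,8-dihydroxy-7-methyl-8,8a-dihydro-1H-isochromen-6(7H)-one | CC[C@H](C)[C@H](O)[C@](C)(O)/C=C/C1=CC2=CC(=O)[C@](C)(O)[C@@H](O)[C@@H]2CO1 | target

**Step count**
Total: 15 steps. Longest linear sequence: 10 steps (steps 1–8, 14, 15); the side chain (steps 9–13) is made in parallel.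

**Steps most likely to fail, with fallbacks**

Step 5. The basic vinyl Grignard may enolise the α-hydroxy ketone, chelate control may be incomplete, or the new tertiary alkoxide may lactonise onto the amide. The fallback uses an alkyne instead of an enol ether as the masked acetyl group. It sets out from 10: ethynylmagnesium bromide (THF, −78 °C), a much less basic nucleophile that also adds through the Cram chelate, gives (2S,3S,4S)-2-{[(tert-butyldimethylsilyl)oxy]methyl}-3,4-dihydroxy-N-methoxy-N,4-dimethylhex-5-ynamide F1. Et3SiOTf and 2,6-lutidine give (2S,3S,4S)-2-{[(tert-butyldimethylsilyl)oxy]methyl}-N-methoxy-N,4-dimethyl-3,4-bis[(triethylsilyl)oxy]hex-5-ynamide F2. Excess 17 converts the Weinreb amide into (4S,5S,6S)-4-{[(tert-butyldimethylsilyl)oxy]methyl}-6-methyl-5,6-bis[(triethylsilyl)oxy]-1-(trimethylsilyl)octa-1,7-diyn-3-one F3. Markovnikov hydration of the terminal alkyne only (Ph3PAuNTf2 cat., wet MeOH) unveils the methyl ketone, and the sequence comes back to the route at 19.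

Step 8. The ynone is base-sensitive, and an enolate on the ynone side could expel a silyloxide. The fallback closes ring B with the enol ether itself as the nucleophile instead of an enolate. It sets out from 15: step 7 is quenched with pH 7 buffer so that enol ether ynone 18 is isolated. BF3·OEt2 (CH2Cl2, −78 °C) then triggers an intramolecular Mukaiyama-type addition of the enol ether to the activated ynone carbonyl. Loss of the tertiary hydroxyl and hydrolysis of the oxocarbenium ion on aqueous work-up give the enynone, and the sequence comes back at 22. It makes no compound outside the list (F0).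

Step 15. Basic fluoride could cause retro-aldol cleavage at C7–C8 or epimerise C8a before the ring closes. The fallback separates deprotection from ring closure and replaces the conjugate addition by π-acid catalysis. It sets out from 32: HF·pyridine buffered with pyridine (THF, 0 °C) removes the three silyl groups under non-basic conditions and pentaol enynone 33 is isolated. Ph3PAuNTf2 (2 mol %, CH2Cl2, 0 °C) then catalyses the 6-endo-dig hydroalkoxylation of the alkyne by the primary hydroxyl, and the sequence comes back at 34. It makes no compound outside the list (F0).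

**Further compounds**
F1 | step 5 | (2S,3S,4S)-2-{[(tert-butyldimethylsilyl)oxy]methyl}-3,4-dihydroxy-N-methoxy-N,4-dimethylhex-5-ynamide | C#C[C@](C)(O)[C@@H](O)[C@@H](C(=O)N(C)OC)CO[Si](C)(C)C(C)(C)C
F2 | step 5 | (2S,3S,4S)-2-{[(tert-butyldimethylsilyl)oxy]methyl}-N-methoxy-N,4-dimethyl-3,4-bis[(triethylsilyl)oxy]hex-5-ynamide | C#C[C@](C)(O[Si](CC)(CC)CC)[C@@H](O[Si](CC)(CC)CC)[C@@H](C(=O)N(C)OC)CO[Si](C)(C)C(C)(C)C
F3 | step 5 | (4S,5S,6S)-4-{[(tert-butyldimethylsilyl)oxy]methyl}-6-methyl-5,6-bis[(triethylsilyl)oxy]-1-(trimethylsilyl)octa-1,7-diyn-3-one | C#C[C@](C)(O[Si](CC)(CC)CC)[C@@H](O[Si](CC)(CC)CC)[C@@H](C(=O)C#C[Si](C)(C)C)CO[Si](C)(C)C(C)(C)C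
F0 | step 8 | none | none
F0 | step 15 | none | none
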